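We start from amounts: Sunday's flask holds 17.0 mM of starting material over 4.00 mM of free catalyst, with no product charged, and we want the share of starting material still there at 3.8 min.

in all of them: free catalyst 4.00 mM

|  | starting material | product | time |
|---|---|---|---|
| Wednesday's | 80.0 mM |  |  |
| Saturday's | 40.0 mM |  |  |
| Monday's | 80.0 mM | 24.0 mM |  |
| Thursday's | 40.0 mM |  |  |
| Sunday's | 17.0 mM |  | 3.8 min |

| run | time / min | [starting material] / mM |
|---|---|---|
| Wednesday's run | 0.63 | 60.2 |
| Wednesday's run | 1.3 | 45.5 |
| Wednesday's run | 1.9 | 33.2 |
| Wednesday's run | 2.5 | 29.3 |
| Wednesday's run | 3.2 | 21.9 |
| Wednesday's run | 3.8 | 17.2 |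
| Saturday's run | 0.63 | 25.5 |
| Saturday's run | 1.3 | 18.7 |
| Saturday's run | 1.9 | 15.5 |
| Saturday's run | 2.5 | 10.6 |
| Saturday's run | 3.2 | 6.7 |
| Saturday's run | 3.8 | 5.4 |
| Monday's run | 0.63 | 63.5 |
| Monday's run | 1.3 | 50.2 |
| Monday's run | 1.9 | 40.5 |
| Monday's run | 2.5 | 35.1 |
| Monday's run | 3.2 | 30.2 |
| Monday's run | 3.8 | 27.4 |
| Thursday's run | 0.63 | 26.1 |
| Thursday's run | 1.3 | 18.8 |
| Thursday's run | 1.9 | 14.3 |
| Thursday's run | 2.5 | 11.5 |
| Thursday's run | 3.2 | 7.7 |
| Thursday's run | 3.8 | 8.5 |

(standard deviation of a reading: 1 mM)

1. the exponent of [starting material] in the starting rate at the charge of the Wednesday's run (at the point where two percent of the starting material have become product) (one fixed amount of product, the same in the runs compared)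
2. starting material in the Sunday's run at 3.8 min, as a share of the starting material charged

- Overall: starting material -> product, with free catalyst as catalyst.
- Constant volume, constant temperature.
- A reading of a species includes what of it is bound.
- An order is taken over about fifteen percent of the charge, up and down.

Our measure is the fractional fall, the share of the starting material present that leaves per minute, reckoned as ln(charge/reading)/time. Up to the first reading it is 0.715 /min in Saturday's flask and 0.678 /min in Thursday's, with a mean of 0.696 /min. We carry this mean as f, the early fractional fall of a product-free flask charged with 40.0 mM of starting material and 4.00 mM of free catalyst, and treat Sunday's fall as pseudo-first-order with it.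

Now Sunday's flask in slow motion. In the first instants it holds no product and less starting material than the other flasks. Wednesday's flask, at twice the charge of Saturday's and with the same free catalyst, read 0.451 /min, so in these flasks the smaller charge shows the steeper fractional fall, and we expect Sunday's to begin above f.

In the middle, product builds up. Monday's flask stands at 40.5 mM at 1.9 min, close to Saturday's charge, yet from there its fractional fall is 0.206 /min. That flask holds added product, though its catalyst is also older. Sunday's charge is smaller than Monday's added product, so the drag should be milder.

We let the two drifts cancel and hold f to the end. That leaves 7.10 %, or 1.21 mM, in Sunday's flask.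

The forecast gives 5 % for that share and 0.32 for the order, holding that “product binds the catalyst competitively”. Its share lies below ours.

The flask gives 8.78 %, so the forecast's share stands within the margin, and an order of 0.048, well below the forecast's.

    free catalyst + starting material ⇌ catalyst-substrate complex, settled at all times (12.20 /M)
    catalyst-substrate complex + free catalyst → product + 2 free catalyst (4014 /M/min)
    free catalyst + product → spent catalyst + product (20.76 /M/min)
    starting material → decomposed substrate (0.2184 /min)

Sunday's 8.78 % is an average fractional fall of 0.640 /min, near our f of 0.696 /min. Part of that fall, 14 % of what is missing, comes from starting material that decomposes by itself. Sunday's flask without that path keeps 21.9 % at 3.8 min, an average fractional fall of 0.399 /min. The gap between the two runs is 0.241 /min, and the constant of the path to decomposed substrate is 0.218 /min.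

The runs stem from a simulated flask for substances that don't exist; noise was put on by code.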